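60.0 % is the coupling partner of this flask written as a fraction of its substrate charge. This partner budget is the number to hold the flask against.

| flask | substrate | coupling partner | remark | time |
|---|---|---|---|---|
| autumn | 10 mM (fed, over 2.0 h) | 12 mM | run made earlier |  |
| winter | 40 mM (fed, over 2.0 h) | 12 mM | run made earlier |  |
| flask | 20 mM (fed, over 2.0 h) | 12.0 mM |  | 15 d |

| run | time / d | substrate / % | target / % |
|---|---|---|---|
| autumn | 1.04 | 11.9 | 58.2 |
| autumn | 3.00 | 10.4 | 59.2 |
| autumn | 5.00 | 10.4 | 60.2 |
| autumn | 8.00 | 10.1 | 60.0 |
| autumn | 10.0 | 10.0 | 60.0 |
| autumn | 15.0 | 10.3 | 59.5 |
| autumn | 20.0 | 10.0 | 59.5 |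
| winter | 1.04 | 76.8 | 17.3 |
| winter | 3.00 | 76.8 | 18.3 |
| winter | 5.00 | 76.3 | 17.4 |
| winter | 8.00 | 77.4 | 16.8 |
| winter | 10.0 | 76.5 | 17.0 |
| winter | 15.0 | 76.2 | 16.9 |
| winter | 20.0 | 75.9 | 17.5 |

(readings scatter by 0.5 percentage points)

- a reading or a percentage of target counts all its forms, free or not
- the reaction counts as stopped when no species that holds the substrate changes by six tenths of a point or more over the second half of the time

- the state of affairs at 15 d: stopped, and by what, or still going (it is still moving / all of the substrate has reacted / the coupling partner has run out first)
- share of the substrate used up at 15 d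
- target at 15 d, in percent of the substrate charged
- side product at 15 d, in percent of the substrate charged

Call u the part of the substrate charge that has reacted without being read as target: one minus substrate minus target. The winter run reads flat within the scatter from its first reading and the autumn run from its reading at 3.00 d, and at 10.0 d target plus twice u lands on each run's budget:

autumn: 60.0 % + 2 × 30.0 % = 120 %, budget 120 %

winter: 17.0 % + 2 × 6.50 % = 30.0 %, budget 30.0 %

So, as read, target costs one partner and u costs two. Once the partner, the limiting reagent, is spent, conversion is the budget minus u and target is the budget minus twice u. The budget is the large term, and you need reckon only the correction u.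

This flask holds less partner than substrate, as the winter run does, whereas the autumn run holds more and ends with 10.0 % of its substrate. So I take the winter run as the neighbour. It has the same partner charge, and I assume u stays the same amount, which as a fraction scales against the substrate charge:

u = 6.50 % × 40 mM / 20 mM = 13.0 %

conversion = 60.0 % − 13.0 % = 47.0 %; target = 34.0 %

That is my reckoning. The forecast, on the ground that “Selectivity improves with substrate”, said the coupling partner has run out first, with conversion 46.2 %, target 32.5 % and side product 13.8 %, so it stands a little apart from mine.

The flask gives the coupling partner has run out first, with conversion 47.0 %, target 34.1 % and side product 12.1 %.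

    substrate + coupling partner → target (k = 44.0 M⁻¹ h⁻¹)
    substrate + 2 coupling partner → side product (k = 3000 M⁻² h⁻¹)
    crystals ⇌ target, rate k3*(cs3 - [target]) while solid is left; crystals form when [target] > cs3 (solubility = 12.0 mM, k = 1.50 h⁻¹)
    coupling partner + target → over-reaction product (k = 3.40 M⁻¹ h⁻¹)

Over-reaction product also holds two partners per substrate, so u here is side product plus its 0.865 %, which makes 13.0 %, and the budget minus that is 47.0 %. The neighbour charged with 4.8 mM of coupling partner has a budget of 24.0 %. Its side product 2.75 % and over-reaction product 0.181 % make u 2.93 %, so the budget minus u is 21.1 %, and that flask's conversion stands at 21.1 %.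

The runs are calculated for substances that don't exist; the scatter is artificial.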